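**Plan**
- The target is read as the (2S,3S,4R)-oxolane: the C2 aryl and the C3 acyloxymethyl arm are cis, and the C3 arm and the C4 benzyl group are trans. The cis C2/C3 pair must be set kinetically.
- Retrosynthesis: cut the coumarate ester C–O bond, then the ring C2–C3 bond (insertion of a C3 carbenoid into the O–CH2–aryl C–H bond), then the diazo group, the O–CH2Ar ether bond and the C4–CH2Ar bond.
- Forward: two vanillin-derived benzyl units are joined to a succinate chain, first by C-alkylation and then by O-alkylation. The acyclic α-diazo ester is closed to the oxolane, the only ring that is made. Ester reduction, acylation with silylated p-coumaric acid and desilylation follow.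
- Enabling feature: the oxolane C2–H is benzylic to the guaiacyl ring, α to O1 and 1,5 to C3. The exocyclic carbon on C3 (C9) is carried at the carboxyl level, where it stabilises the diazo compound and later becomes the CH2O arm.
- Stereochemistry: C4 comes from an Evans alkylation with the (R)-oxazolidinone. C2 and C3 come from the insertion: aryl trans to the C4 benzyl group, ester cis to the aryl group.

Key step: step 10

Remark: TIPS = triisopropylsilyl, PTTL = N-phthaloyl-tert-leucinate. Ring positions are given in oxolane numbering (O1, C2 aryl, C3 arm, C4 benzyl, C5).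

**Step 1**
Reactants: 1 vanillin
Product: 2 3-methoxy-4-(triisopropylsilyloxy)benzaldehyde
Conditions: TIPSCl, imidazole, DMF, rt
Reagents that add atoms: chlorotriisopropylsilane, CC(C)[Si](Cl)(C(C)C)C(C)C
Why: Imidazole-promoted O-silylation of the phenol; the aryl TIPS ether should survive amide bases, hydrides and the carbenoid step and is removed by fluoride at the end.

**Step 2**
Reactants: 2 3-methoxy-4-(triisopropylsilyloxy)benzaldehyde
Product: 3 [3-methoxy-4-(triisopropylsilyloxy)phenyl]methanol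
Conditions: NaBH4, MeOH/THF, 0 °C
Reagents that add atoms: none
Why: Borohydride reduction of the aromatic aldehyde to the benzylic alcohol.

**Step 3**
Reactants: 3 [3-methoxy-4-(triisopropylsilyloxy)phenyl]methanol
Product: 4 [4-(bromomethyl)-2-methoxyphenoxy]triisopropylsilane
Conditions: CBr4, PPh3, CH2Cl2, 0 °C; used at once
Reagents that add atoms: tetrabromomethane, BrC(Br)(Br)Br
Why: Appel bromination converts the benzylic alcohol into the bromide under neutral conditions that the aryl silyl ether tolerates.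

**Step 4**
Reactants: 3 [3-methoxy-4-(triisopropylsilyloxy)phenyl]methanol
Product: 5 [3-methoxy-4-(triisopropylsilyloxy)phenyl]methyl 2,2,2-trichloroacetimidate
Conditions: Cl3CCN, DBU (10 mol %), CH2Cl2, 0 °C
Reagents that add atoms: trichloroacetonitrile, ClC(Cl)(Cl)C#N
Why: Base-catalysed addition of the alcohol to trichloroacetonitrile (imidate formation) gives a benzyl donor that is activated by mild acid.

**Step 5**
Reactants: 6 4-tert-butoxy-4-oxobutanoic acid; 7 (4R)-4-benzyl-1,3-oxazolidin-2-one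
Product: 9 tert-butyl 4-[(4R)-4-benzyl-2-oxo-1,3-oxazolidin-3-yl]-4-oxobutanoate, via mixed pivalic anhydride 8 (not isolated)
Conditions: t-BuCOCl, Et3N, THF, −20 °C; then 7, LiCl, rt
Reagents that add atoms: pivaloyl chloride, CC(C)(C)C(=O)Cl (its acyl group is carried by intermediate 8 only)
Why: N-Acylation of the oxazolidinone by the mixed pivalic anhydride under LiCl/Et3N activation (standard Evans imide formation); the hindered pivaloyl carbonyl is not attacked.

**Step 6**
Reactants: 9 tert-butyl 4-[(4R)-4-benzyl-2-oxo-1,3-oxazolidin-3-yl]-4-oxobutanoate; 4 [4-(bromomethyl)-2-methoxyphenoxy]triisopropylsilane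
Product: 11 tert-butyl (3R)-4-[(4R)-4-benzyl-2-oxo-1,3-oxazolidin-3-yl]-3-[[3-methoxy-4-(triisopropylsilyloxy)phenyl]methyl]-4-oxobutanoate, via sodium Z-enolate 10 (not isolated)
Conditions: NaN(SiMe3)2, THF, −78 °C; then 4, −78 °C to −40 °C
Reagents that add atoms: sodium bis(trimethylsilyl)amide, C[Si](C)(C)[N-][Si](C)(C)C.[Na+] (the sodium of intermediate 10 only)
Why: Evans asymmetric alkylation: the chelated sodium Z-enolate of the imide, formed in preference to the ester enolate, is alkylated on the face opposite the benzyl group of the (R)-auxiliary, which should set the future oxolane C4 (3R in 11).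

**Step 7**
Reactants: 11 tert-butyl (3R)-4-[(4R)-4-benzyl-2-oxo-1,3-oxazolidin-3-yl]-3-[[3-methoxy-4-(triisopropylsilyloxy)phenyl]methyl]-4-oxobutanoate
Product: 12 tert-butyl (3R)-3-(hydroxymethyl)-4-[3-methoxy-4-(triisopropylsilyloxy)phenyl]butanoate
Conditions: LiBH4, H2O (1 equiv), Et2O, 0 °C
Reagents that add atoms: none
Why: LiBH4 reduces the activated imide carbonyl to the primary alcohol and releases the auxiliary (reductive auxiliary cleavage), while the hindered tert-butyl ester should stay intact and unlactonised.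

**Step 8**
Reactants: 12 tert-butyl (3R)-3-(hydroxymethyl)-4-[3-methoxy-4-(triisopropylsilyloxy)phenyl]butanoate; 5 [3-methoxy-4-(triisopropylsilyloxy)phenyl]methyl 2,2,2-trichloroacetimidate
Product: 13 tert-butyl (3R)-4-[3-methoxy-4-(triisopropylsilyloxy)phenyl]-3-[[[3-methoxy-4-(triisopropylsilyloxy)phenyl]methoxy]methyl]butanoate
Conditions: 5 (1.5 equiv), PPTS (10 mol %), CH2Cl2, 0 °C to rt
Reagents that add atoms: none
Why: Acid-catalysed O-benzylation with an electron-rich benzylic trichloroacetimidate (as in PMB or 3,4-dimethoxybenzyl ether formation) alkylates the alcohol without forming an alkoxide that would lactonise onto the ester.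

**Step 9**
Reactants: 13 tert-butyl (3R)-4-[3-methoxy-4-(triisopropylsilyloxy)phenyl]-3-[[[3-methoxy-4-(triisopropylsilyloxy)phenyl]methoxy]methyl]butanoate
Product: 15 tert-butyl (3R)-2-diazo-4-[3-methoxy-4-(triisopropylsilyloxy)phenyl]-3-[[[3-methoxy-4-(triisopropylsilyloxy)phenyl]methoxy]methyl]butanoate, via α-trifluoroacetyl ester 14 (not isolated)
Conditions: LiN(SiMe3)2, THF, −78 °C, then CF3CO2CH2CF3; then 4-AcNHC6H4SO2N3, Et3N, H2O (1 equiv), MeCN, rt
Reagents that add atoms: 2,2,2-trifluoroethyl trifluoroacetate, O=C(OCC(F)(F)F)C(F)(F)F (trifluoroacetyl group of intermediate 14 only); 4-acetamidobenzenesulfonyl azide, CC(=O)Nc1ccc(cc1)S(=O)(=O)N=[N+]=[N-]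
Why: Deacylative (Regitz-type) diazo transfer: C-trifluoroacetylation of the ester enolate makes the α-position acidic enough for diazo transfer from the sulfonyl azide, and the trifluoroacetyl group leaves as the N-sulfonyl trifluoroacetamide; C4 is not enolisable.

**Step 10**
Reactants: 15 tert-butyl (3R)-2-diazo-4-[3-methoxy-4-(triisopropylsilyloxy)phenyl]-3-[[[3-methoxy-4-(triisopropylsilyloxy)phenyl]methoxy]methyl]butanoate
Product: 16 tert-butyl (2S,3R,4R)-2-[3-methoxy-4-(triisopropylsilyloxy)phenyl]-4-[[3-methoxy-4-(triisopropylsilyloxy)phenyl]methyl]oxolane-3-carboxylate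
Conditions: the matched enantiomer of Rh2(PTTL)4 (dirhodium tetrakis[N-phthaloyl-tert-leucinate], 1 mol %), toluene, −78 °C to −40 °C, slow addition of 15
Reagents that add atoms: none
Why: Loss of N2 from 15 at the dirhodium centre should give an electrophilic rhodium carbenoid at the future C3, which inserts in a concerted, asynchronous (hydride-transfer-like) manner into the C–H bond of the O–CH2–aryl group lying 1,5 to it. The closest known reaction type is the intramolecular rhodium-carbenoid C–H insertion of α-alkyl-α-diazo esters and α-diazo lactones into benzylic and O-benzylic C–H bonds, which gives cis-2-aryl cyclopentane- and oxolane-3-carboxyl compounds. The oxolane closes by 1,5 C–H insertion, forming the C2–C3 bond through a chair-like transition state. C2 is controlled by the C4 stereocentre (benzyl and aryl both pseudo-equatorial, hence trans across the ring), and C3 by the kinetic preference of this insertion, reinforced by the phthalimido-carboxylate ligands, for ester cis to aryl, which also places the ester trans to the C4 benzyl group. The step needs chemoselectivity over 1,2-hydride shift from C4–H and over attack on the aryl rings; the C2–H bond, activated by both the O1 lone pair and the electron-rich guaiacyl ring, together with the bulky carboxylate ligands and the low temperature, should secure it.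

**Step 11**
Reactants: 16 tert-butyl (2S,3R,4R)-2-[3-methoxy-4-(triisopropylsilyloxy)phenyl]-4-[[3-methoxy-4-(triisopropylsilyloxy)phenyl]methyl]oxolane-3-carboxylate
Product: 17 [(2S,3S,4R)-2-[3-methoxy-4-(triisopropylsilyloxy)phenyl]-4-[[3-methoxy-4-(triisopropylsilyloxy)phenyl]methyl]oxolan-3-yl]methanol
Conditions: LiAlH4, THF, 0 °C
Reagents that add atoms: none
Why: Hydride reduction of the ester to the primary alcohol should be faster than enolisation at 0 °C, so the C3 configuration (cis to aryl) is kept; aryl silyl ethers and the oxolane are inert to LiAlH4.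

**Step 12**
Reactants: 18 p-coumaric acid
Product: 20 (2E)-3-[4-(triisopropylsilyloxy)phenyl]prop-2-enoic acid, via bis-silylated silyl ester 19 (not isolated)
Conditions: TIPSCl (2.2 equiv), imidazole, DMF, rt; then AcOH/THF/H2O, rt
Reagents that add atoms: chlorotriisopropylsilane, CC(C)[Si](Cl)(C(C)C)C(C)C
Why: Silylation of both acidic OH groups followed by selective hydrolysis of the much more labile silyl ester leaves the phenol protected as its TIPS ether; the E alkene is untouched.

**Step 13**
Reactants: 17 [(2S,3S,4R)-2-[3-methoxy-4-(triisopropylsilyloxy)phenyl]-4-[[3-methoxy-4-(triisopropylsilyloxy)phenyl]methyl]oxolan-3-yl]methanol; 20 (2E)-3-[4-(triisopropylsilyloxy)phenyl]prop-2-enoic acid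
Product: 21 [(2S,3S,4R)-2-[3-methoxy-4-(triisopropylsilyloxy)phenyl]-4-[[3-methoxy-4-(triisopropylsilyloxy)phenyl]methyl]oxolan-3-yl]methyl (2E)-3-[4-(triisopropylsilyloxy)phenyl]prop-2-enoate
Conditions: EDC·HCl, DMAP (cat.), CH2Cl2, 0 °C to rt
Reagents that add atoms: none
Why: Steglich esterification (carbodiimide activation, DMAP acyl transfer) of the primary alcohol under neutral conditions that leave C2 and C3 untouched.

**Step 14**
Reactants: 21 [(2S,3S,4R)-2-[3-methoxy-4-(triisopropylsilyloxy)phenyl]-4-[[3-methoxy-4-(triisopropylsilyloxy)phenyl]methyl]oxolan-3-yl]methyl (2E)-3-[4-(triisopropylsilyloxy)phenyl]prop-2-enoate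
Product: 22 [(2S,3S,4R)-2-(4-hydroxy-3-methoxyphenyl)-4-[(4-hydroxy-3-methoxyphenyl)methyl]oxolan-3-yl]methyl (2E)-3-(4-hydroxyphenyl)prop-2-enoate
Conditions: Bu4NF/AcOH (1:1), THF, 0 °C
Reagents that add atoms: none
Why: Buffered fluoride cleaves the three aryl Si–O bonds; acetic acid protonates the phenoxides at once, which should protect the cinnamate ester and prevent phenoxide-driven opening of the 2-aryl oxolane through a quinone methide.

**Compound list**
1 | vanillin (4-hydroxy-3-methoxybenzaldehyde) | COc1cc(C=O)ccc1O | starting material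
2 | 3-methoxy-4-(triisopropylsilyloxy)benzaldehyde | COc1cc(C=O)ccc1O[Si](C(C)C)(C(C)C)C(C)C | intermediate
3 | [3-methoxy-4-(triisopropylsilyloxy)phenyl]methanol | COc1cc(CO)ccc1O[Si](C(C)C)(C(C)C)C(C)C | intermediate
4 | [4-(bromomethyl)-2-methoxyphenoxy]triisopropylsilane | COc1cc(CBr)ccc1O[Si](C(C)C)(C(C)C)C(C)C | intermediate
5 | [3-methoxy-4-(triisopropylsilyloxy)phenyl]methyl 2,2,2-trichloroacetimidate | COc1cc(COC(=N)C(Cl)(Cl)Cl)ccc1O[Si](C(C)C)(C(C)C)C(C)C | intermediate
6 | 4-tert-butoxy-4-oxobutanoic acid (mono-tert-butyl succinate) | CC(C)(C)OC(=O)CCC(=O)O | starting material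
7 | (4R)-4-benzyl-1,3-oxazolidin-2-one | O=C1N[C@H](Cc2ccccc2)CO1 | starting material
8 | 4-tert-butoxy-4-oxobutanoic pivalic anhydride | CC(C)(C)OC(=O)CCC(=O)OC(=O)C(C)(C)C | intermediate
9 | tert-butyl 4-[(4R)-4-benzyl-2-oxo-1,3-oxazolidin-3-yl]-4-oxobutanoate | CC(C)(C)OC(=O)CCC(=O)N1[C@H](Cc2ccccc2)COC1=O | intermediate
10 | sodium Z-enolate of 9 | CC(C)(C)OC(=O)C/C=C(\[O-])N1[C@H](Cc2ccccc2)COC1=O.[Na+] | intermediate
11 | tert-butyl (3R)-4-[(4R)-4-benzyl-2-oxo-1,3-oxazolidin-3-yl]-3-[[3-methoxy-4-(triisopropylsilyloxy)phenyl]methyl]-4-oxobutanoate | COc1cc(C[C@H](CC(=O)OC(C)(C)C)C(=O)N2[C@H](Cc3ccccc3)COC2=O)ccc1O[Si](C(C)C)(C(C)C)C(C)C | intermediate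
12 | tert-butyl (3R)-3-(hydroxymethyl)-4-[3-methoxy-4-(triisopropylsilyloxy)phenyl]butanoate | COc1cc(C[C@H](CC(=O)OC(C)(C)C)CO)ccc1O[Si](C(C)C)(C(C)C)C(C)C | intermediate
13 | tert-butyl (3R)-4-[3-methoxy-4-(triisopropylsilyloxy)phenyl]-3-[[[3-methoxy-4-(triisopropylsilyloxy)phenyl]methoxy]methyl]butanoate | COc1cc(C[C@H](CC(=O)OC(C)(C)C)COCc2ccc(O[Si](C(C)C)(C(C)C)C(C)C)c(OC)c2)ccc1O[Si](C(C)C)(C(C)C)C(C)C | intermediate
14 | tert-butyl (3R)-4-[3-methoxy-4-(triisopropylsilyloxy)phenyl]-3-[[[3-methoxy-4-(triisopropylsilyloxy)phenyl]methoxy]methyl]-2-(trifluoroacetyl)butanoate (C2 epimers, enolised) | COc1cc(C[C@H](C(C(=O)C(F)(F)F)C(=O)OC(C)(C)C)COCc2ccc(O[Si](C(C)C)(C(C)C)C(C)C)c(OC)c2)ccc1O[Si](C(C)C)(C(C)C)C(C)C | intermediate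
15 | tert-butyl (3R)-2-diazo-4-[3-methoxy-4-(triisopropylsilyloxy)phenyl]-3-[[[3-methoxy-4-(triisopropylsilyloxy)phenyl]methoxy]methyl]butanoate | COc1cc(C[C@H](C(=[N+]=[N-])C(=O)OC(C)(C)C)COCc2ccc(O[Si](C(C)C)(C(C)C)C(C)C)c(OC)c2)ccc1O[Si](C(C)C)(C(C)C)C(C)C | intermediate
16 | tert-butyl (2S,3R,4R)-2-[3-methoxy-4-(triisopropylsilyloxy)phenyl]-4-[[3-methoxy-4-(triisopropylsilyloxy)phenyl]methyl]oxolane-3-carboxylate | COc1cc(C[C@H]2CO[C@H](c3ccc(O[Si](C(C)C)(C(C)C)C(C)C)c(OC)c3)[C@@H]2C(=O)OC(C)(C)C)ccc1O[Si](C(C)C)(C(C)C)C(C)C | intermediate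
17 | [(2S,3S,4R)-2-[3-methoxy-4-(triisopropylsilyloxy)phenyl]-4-[[3-methoxy-4-(triisopropylsilyloxy)phenyl]methyl]oxolan-3-yl]methanol | COc1cc(C[C@H]2CO[C@H](c3ccc(O[Si](C(C)C)(C(C)C)C(C)C)c(OC)c3)[C@@H]2CO)ccc1O[Si](C(C)C)(C(C)C)C(C)C | intermediate
18 | p-coumaric acid ((2E)-3-(4-hydroxyphenyl)prop-2-enoic acid) | OC(=O)/C=C/c1ccc(O)cc1 | starting material
19 | triisopropylsilyl (2E)-3-[4-(triisopropylsilyloxy)phenyl]prop-2-enoate | CC(C)[Si](OC(=O)/C=C/c1ccc(O[Si](C(C)C)(C(C)C)C(C)C)cc1)(C(C)C)C(C)C | intermediate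
20 | (2E)-3-[4-(triisopropylsilyloxy)phenyl]prop-2-enoic acid | OC(=O)/C=C/c1ccc(O[Si](C(C)C)(C(C)C)C(C)C)cc1 | intermediate
21 | [(2S,3S,4R)-2-[3-methoxy-4-(triisopropylsilyloxy)phenyl]-4-[[3-methoxy-4-(triisopropylsilyloxy)phenyl]methyl]oxolan-3-yl]methyl (2E)-3-[4-(triisopropylsilyloxy)phenyl]prop-2-enoate | COc1cc(C[C@H]2CO[C@H](c3ccc(O[Si](C(C)C)(C(C)C)C(C)C)c(OC)c3)[C@@H]2COC(=O)/C=C/c2ccc(O[Si](C(C)C)(C(C)C)C(C)C)cc2)ccc1O[Si](C(C)C)(C(C)C)C(C)C | intermediate
22 | [(2S,3S,4R)-2-(4-hydroxy-3-methoxyphenyl)-4-[(4-hydroxy-3-methoxyphenyl)methyl]oxolan-3-yl]methyl (2E)-3-(4-hydroxyphenyl)prop-2-enoate | COc1cc(C[C@H]2CO[C@H](c3ccc(O)c(OC)c3)[C@@H]2COC(=O)/C=C/c2ccc(O)cc2)ccc1O | target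

**Step count**
Total: 14 steps. Longest linear sequence: 11 steps (1, 2, 3, 6, 7, 8, 9, 10, 11, 13, 14).

**Steps most likely to fail**

Step 10. The carbenoid may be lost to 1,2-hydride shift from the C4–H bond or to attack on an aryl ring. The insertion may also show poor facial selectivity if the chiral catalyst and the C4 stereocentre are mismatched (calibration runs would settle the choice of enantiomer).

Step 9. C-Trifluoroacetylation of the hindered, β-branched ester enolate may be incomplete, or the acyl group may be lost again before diazo transfer. The fallback sets out from 13 and returns at 15. The potassium enolate of 13 (KN(SiMe3)2, THF, −78 °C) is azidated with 2,4,6-triisopropylbenzenesulfonyl azide and quenched with AcOH to give the α-azido ester F1 (epimers at the new carbon). Staudinger reduction (PMe3, THF/H2O) gives the α-amino ester F2. Diazotisation with isoamyl nitrite and catalytic AcOH in CHCl3 at reflux should give 15.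

Step 8. The γ-hydroxy tert-butyl ester may lactonise under acid, or the electron-rich imidate may ionise and rearrange before it alkylates the alcohol. The fallback sets out from 12 and returns at 13. The alcohol is silylated (TMSCl, Et3N, CH2Cl2) to its trimethylsilyl ether F3. Reductive etherification of F3 with aldehyde 2 (Et3SiH, TMSOTf cat., CH2Cl2, −78 °C) then builds the benzylic ether from the carbonyl compound instead of from a benzyl cation donor and gives 13.

**Further compounds**
F1 | step 9 | tert-butyl (3R)-2-azido-4-[3-methoxy-4-(triisopropylsilyloxy)phenyl]-3-[[[3-methoxy-4-(triisopropylsilyloxy)phenyl]methoxy]methyl]butanoate | COc1cc(C[C@H](C(N=[N+]=[N-])C(=O)OC(C)(C)C)COCc2ccc(O[Si](C(C)C)(C(C)C)C(C)C)c(OC)c2)ccc1O[Si](C(C)C)(C(C)C)C(C)C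
F2 | step 9 | tert-butyl (3R)-2-amino-4-[3-methoxy-4-(triisopropylsilyloxy)phenyl]-3-[[[3-methoxy-4-(triisopropylsilyloxy)phenyl]methoxy]methyl]butanoate | COc1cc(C[C@H](C(N)C(=O)OC(C)(C)C)COCc2ccc(O[Si](C(C)C)(C(C)C)C(C)C)c(OC)c2)ccc1O[Si](C(C)C)(C(C)C)C(C)C
F3 | step 8 | tert-butyl (3R)-4-[3-methoxy-4-(triisopropylsilyloxy)phenyl]-3-[(trimethylsilyloxy)methyl]butanoate | COc1cc(C[C@H](CC(=O)OC(C)(C)C)CO[Si](C)(C)C)ccc1O[Si](C(C)C)(C(C)C)C(C)C
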